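**Retrosynthetic overview**
- The last operation is acidic. It turns a C3 diethyl acetal into the C3 aldehyde and frees O6, O2′ and O4′ from MOM ethers.
- The furan is the only ring that is made, since both benzene rings are bought. It is cut at C3–C3a and O1–C2. O1/C7a/C3a come from an N‑aryloxyacetamide and C2/C3 from an aryl–C≡C–CH(OEt)2 alkyne, joined by a redox‑neutral Cp*Rh(III) [3+2] annulation.
- The feature that carries the plan is C7a. It holds O1 and sits between C7 (prenyl) and C3a, so the aryloxyamide has a single ortho C–H, the future C3a. C2 (aryl) and C3 (formyl carbon) form the aryl/alkyl‑type pair that orients an unsymmetrical alkyne.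
- Aryloxyamide: resorcinol → bis‑MOM ether → C2 lithiation and prenylation → loss of one MOM → O‑amination → N‑acetylation.
- Alkyne: 4,6‑dibromoresorcinol → bis‑MOM ether → single Br/Li exchange and prenylation → Sonogashira coupling with 3,3‑diethoxyprop‑1‑yne.

Key step: step 9

Assumption: eryvarin Q has no stereocentre, and both alkenes end in a gem‑dimethyl group. The SMILES therefore defines one achiral compound and no enantiomer has to be controlled. Abbreviations: prenyl = 3‑methylbut‑2‑en‑1‑yl, MOM = methoxymethyl.

**Step 1**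
Reactants: 1 resorcinol
Product: 2 1,3‑bis(methoxymethoxy)benzene
Conditions: MOMCl (2.4 equiv), K2CO3, acetone, 0 °C→rt
Reagents that add atoms: chloromethyl methyl ether, COCCl
Why: Williamson‑type O‑alkylation of both phenols with the reactive α‑chloro ether should give the bis‑acetal, which is inert to organolithiums and directs the metalation in the next step.

**Step 2**
Reactants: 2 1,3‑bis(methoxymethoxy)benzene; 3 prenyl bromide (1‑bromo‑3‑methylbut‑2‑ene)
Product: 5 1,3‑bis(methoxymethoxy)‑2‑prenylbenzene, via 2‑lithio‑1,3‑bis(methoxymethoxy)benzene 4 (not isolated)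
Conditions: n‑BuLi (1.1 equiv), THF, 0 °C→rt; then 3, −78 °C→rt
Reagents that add atoms: none
Why: In this directed ortho‑metalation the C2–H between the two MOM ethers is the most acidic, doubly chelated site, and aryllithium 4 displaces bromide at the primary allylic carbon of 3 (SN2, the hindered γ‑carbon disfavouring SN2′), which places a linear prenyl group at the future C7.

**Step 3**
Reactants: 5 1,3‑bis(methoxymethoxy)‑2‑prenylbenzene
Product: 6 3‑(methoxymethoxy)‑2‑prenylphenol
Conditions: p‑TsOH·H2O (10 mol%), MeOH, 40 °C, quenched (NaHCO3) at partial conversion; recovered 5 recycled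
Reagents that add atoms: none
Why: Acid‑catalysed transacetalisation to methanol removes one of two equivalent MOM groups, so the reaction is stopped early, phenol 6 is separated from neutral 5 by extraction into cold dilute NaOH, and the catalytic acid in methanol is too weak to protonate the trisubstituted alkene.

**Step 4**
Reactants: 6 3‑(methoxymethoxy)‑2‑prenylphenol
Product: 8 O‑[3‑(methoxymethoxy)‑2‑prenylphenyl]hydroxylamine, via potassium phenoxide 7 (not isolated)
Conditions: KOt‑Bu (1.05 equiv), DMF, 0 °C; then O‑(2,4‑dinitrophenyl)hydroxylamine (1.1 equiv), 0 °C→rt; used at once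
Reagents that add atoms: O‑(2,4‑dinitrophenyl)hydroxylamine, NOc1ccc(cc1[N+](=O)[O-])[N+](=O)[O-]
Why: In this electrophilic amination phenoxide 7 attacks the reagent nitrogen in an SN2 displacement of the stabilised 2,4‑dinitrophenoxide, a known route to oxygenated aryloxyamines, and without a metal catalyst the reagent leaves the alkene untouched.

**Step 5**
Reactants: 8 O‑[3‑(methoxymethoxy)‑2‑prenylphenyl]hydroxylamine
Product: 9 N‑[3‑(methoxymethoxy)‑2‑prenylphenoxy]acetamide
Conditions: Ac2O (1.05 equiv), CH2Cl2, 0 °C→rt
Reagents that add atoms: acetic anhydride, CC(=O)OC(C)=O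
Why: N‑acylation of the α‑effect NH2 group with one equivalent of anhydride is fast at 0 °C and should stop at the mono‑amide, which is the oxidising directing group of the key step.

**Step 6**
Reactants: 10 4,6‑dibromoresorcinol
Product: 11 1,5‑dibromo‑2,4‑bis(methoxymethoxy)benzene
Conditions: MOMCl (2.4 equiv), K2CO3, acetone, 0 °C→rt
Reagents that add atoms: chloromethyl methyl ether, COCCl
Why: Williamson‑type O‑alkylation of the two acidified phenols gives a bis‑acetal that tolerates the halogen–metal exchange that follows.

**Step 7**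
Reactants: 11 1,5‑dibromo‑2,4‑bis(methoxymethoxy)benzene; 3 prenyl bromide
Product: 13 1‑bromo‑2,4‑bis(methoxymethoxy)‑5‑prenylbenzene, via monolithiated bromoarene 12 (not isolated)
Conditions: n‑BuLi (1.0 equiv), THF, −78 °C; then 3 (1.2 equiv), −78 °C→rt
Reagents that add atoms: none
Why: Bromine–lithium exchange with exactly one equivalent of n‑BuLi stops at mono‑anion 12, which is stabilised by its ortho MOM oxygen while a second exchange would build a dianion, and fast SN2 allylation installs the C5′ prenyl group and leaves the other bromide to mark C1′.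

**Step 8**
Reactants: 13 1‑bromo‑2,4‑bis(methoxymethoxy)‑5‑prenylbenzene; 14 3,3‑diethoxyprop‑1‑yne
Product: 15 1‑(3,3‑diethoxyprop‑1‑yn‑1‑yl)‑2,4‑bis(methoxymethoxy)‑5‑prenylbenzene
Conditions: PdCl2(MeCN)2 (2 mol%), XPhos (6 mol%), Cs2CO3 (2 equiv), MeCN, 80 °C
Reagents that add atoms: none
Why: In this copper‑free Sonogashira coupling the bulky electron‑rich biarylphosphine makes oxidative addition to the electron‑rich ortho‑alkoxy bromide feasible, the carbonate base leaves MOM ethers and acetal intact, and the trisubstituted alkene does not compete in carbopalladation.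

**Step 9**
Reactants: 9 N‑[3‑(methoxymethoxy)‑2‑prenylphenoxy]acetamide; 15 aryl propynal diethyl acetal
Product: 18 2‑[2,4‑bis(methoxymethoxy)‑5‑prenylphenyl]‑3‑(diethoxymethyl)‑6‑(methoxymethoxy)‑7‑prenylbenzofuran, via (E)‑enamide 16 (not isolated), via 2‑acetamido‑2,3‑dihydrobenzofuran 17 (not isolated)
Conditions: [Cp*RhCl2]2 (5 mol%), CsOAc (25 mol%), AcOH (1.2 equiv), 15 (1.2 equiv), CH2Cl2, rt
Reagents that add atoms: none
Why: Acetate‑assisted metalation–deprotonation of N‑bound 9 takes the one free ortho C–H (future C3a) to give a five‑membered rhodacycle, alkyne 15 inserts syn into the Rh–aryl bond (C3–C3a), and the N–O bond then re‑oxidises the metal from within, moving nitrogen onto the rhodium‑bound carbon (C2) so that protonolysis releases (E)‑enamide 16 and Cp*Rh(III). Acetic acid protonates 16 at C3 to an N‑acyliminium ion at C2 that is stabilised by the 2′,4′‑dialkoxyaryl group, the freed phenol O1 adds to it in a 5‑exo‑trig closure (O1–C2) to give aminal 17, and loss of acetamide and of the C3 proton aromatises the furan, the only ring closed. The closest known reaction is the redox‑neutral Cp*Rh(III) [3+2] annulation of N‑phenoxyacetamides with internal aryl–alkyl alkynes in CH2Cl2/AcOH, which gives 2‑aryl‑3‑alkylbenzofurans. Two selectivities are needed: the C–H site is fixed because the prenyl group occupies the other ortho carbon (future C7), and the alkyne orientation (aryl‑bearing carbon on rhodium, hence at C2) follows the usual aryl‑next‑to‑metal preference, may be reinforced by contact of the ortho MOM oxygen with the cationic metal, and keeps the ethoxy groups γ to rhodium, where β‑alkoxide elimination cannot occur. No external oxidant is present, so both trisubstituted alkenes should survive, MOM ethers and the propargylic acetal tolerate acetic acid at room temperature, and any early loss of the now activated acetal in 18 only anticipates step 10. No stereocentre remains, because the two in 17 are erased on aromatisation.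

**Step 10**
Reactants: 18 3‑(diethoxymethyl)benzofuran tris‑MOM ether
Product: 20 eryvarin Q, via tris‑MOM aldehyde 19 (not isolated)
Conditions: 3 M aq. HCl–MeOH–THF (1:3:3), 40 °C; then dilution with H2O, rt
Reagents that add atoms: water, O
Why: In this acid‑catalysed acetal hydrolysis and transacetalisation the benzofuran‑3‑yl acetal ionises first (its oxocarbenium ion is stabilised by O1) to give 19, the three aryl MOM groups then pass their CH2 to methanol, which keeps formaldehyde away from the resorcinol ring, the dilute acid and modest temperature should stay below what is needed to protonate the prenyl alkenes, and the final dilution with water returns any methyl acetal or cyclic O2′ mixed acetal to the hydrogen‑bonded aldehyde.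

**Compound list**
1 | resorcinol | Oc1cccc(O)c1 | starting material
2 | 1,3‑bis(methoxymethoxy)benzene | COCOc1cccc(OCOC)c1 | intermediate
3 | prenyl bromide | CC(C)=CCBr | starting material
4 | 2‑lithio‑1,3‑bis(methoxymethoxy)benzene | [Li]c1c(OCOC)cccc1OCOC | intermediate
5 | 1,3‑bis(methoxymethoxy)‑2‑prenylbenzene | COCOc1cccc(OCOC)c1CC=C(C)C | intermediate
6 | 3‑(methoxymethoxy)‑2‑prenylphenol | COCOc1cccc(O)c1CC=C(C)C | intermediate
7 | potassium 3‑(methoxymethoxy)‑2‑prenylphenoxide | [K+].[O-]c1cccc(OCOC)c1CC=C(C)C | intermediate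
8 | O‑[3‑(methoxymethoxy)‑2‑prenylphenyl]hydroxylamine | NOc1cccc(OCOC)c1CC=C(C)C | intermediate
9 | N‑[3‑(methoxymethoxy)‑2‑prenylphenoxy]acetamide | CC(=O)NOc1cccc(OCOC)c1CC=C(C)C | intermediate
10 | 4,6‑dibromoresorcinol | Oc1cc(O)c(Br)cc1Br | starting material
11 | 1,5‑dibromo‑2,4‑bis(methoxymethoxy)benzene | COCOc1cc(OCOC)c(Br)cc1Br | intermediate
12 | [5‑bromo‑2,4‑bis(methoxymethoxy)phenyl]lithium | [Li]c1cc(Br)c(OCOC)cc1OCOC | intermediate
13 | 1‑bromo‑2,4‑bis(methoxymethoxy)‑5‑prenylbenzene | COCOc1cc(OCOC)c(CC=C(C)C)cc1Br | intermediate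
14 | 3,3‑diethoxyprop‑1‑yne | C#CC(OCC)OCC | starting material
15 | 1‑(3,3‑diethoxyprop‑1‑yn‑1‑yl)‑2,4‑bis(methoxymethoxy)‑5‑prenylbenzene | COCOc1cc(OCOC)c(CC=C(C)C)cc1C#CC(OCC)OCC | intermediate
16 | (E)‑enamide, hydroxyaryl group cis to NHAc | CC(=O)N/C(c1cc(CC=C(C)C)c(OCOC)cc1OCOC)=C(\c1ccc(OCOC)c(CC=C(C)C)c1O)C(OCC)OCC | intermediate
17 | 2‑acetamido‑2‑aryl‑3‑(diethoxymethyl)‑2,3‑dihydrobenzofuran (transient stereoisomer mixture, configuration undefined and lost) | CC(=O)NC1(c2cc(CC=C(C)C)c(OCOC)cc2OCOC)Oc2c(CC=C(C)C)c(OCOC)ccc2C1C(OCC)OCC | intermediate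
18 | 2‑[2,4‑bis(methoxymethoxy)‑5‑prenylphenyl]‑3‑(diethoxymethyl)‑6‑(methoxymethoxy)‑7‑prenylbenzofuran | COCOc1cc(OCOC)c(CC=C(C)C)cc1-c1oc2c(CC=C(C)C)c(OCOC)ccc2c1C(OCC)OCC | intermediate
19 | 2‑[2,4‑bis(methoxymethoxy)‑5‑prenylphenyl]‑6‑(methoxymethoxy)‑7‑prenylbenzofuran‑3‑carbaldehyde | COCOc1cc(OCOC)c(CC=C(C)C)cc1-c1oc2c(CC=C(C)C)c(OCOC)ccc2c1C=O | intermediate
20 | eryvarin Q | CC(C)=CCc1cc(-c2oc3c(CC=C(C)C)c(O)ccc3c2C=O)c(O)cc1O | target

**Step count**
Total steps: 10. Longest linear sequence: 7 (steps 1–5, 9, 10).

**Steps most likely to fail**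

1. **Step 9.**
   - Risk: the alkyne may insert the other way round, with the acetal carbon on rhodium, after which β‑ethoxide elimination drains the intermediate. Alternatively the hindered, electron‑rich alkyne may insert so slowly that the N–O bond of 9 is simply reduced.
   - Fallback: it sets out from aryloxyamine 8 and bromide 13 and returns at aldehyde 19. The C–H activation is replaced by a [3,3]‑sigmatropic benzofuran synthesis.
   - Bromide 13 is exchanged with n‑BuLi (THF, −78 °C) to the aryllithium F1 and acylated with N‑methoxy‑N‑methylacetamide to the acetophenone F2.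
   - Condensation of F2 with 8 (PPTS cat., EtOH, rt→40 °C) gives the O‑aryl ketoxime ether F3.
   - N‑Trifluoroacetylation (trifluoroacetyl triflate, DMAP, CH2Cl2, rt) triggers ene‑hydroxylamine formation, a [3,3] shift to the only free ortho carbon, cyclisation and loss of trifluoroacetamide, to give the 3‑unsubstituted 2‑arylbenzofuran F4.
   - Vilsmeier–Haack formylation at the nucleophilic C3 (POCl3, DMF, 0 °C→rt; aq. NaOAc) gives 19, which is then isolated and deprotected as in step 10.

2. **Step 10.**
   - Risk: the liberated O6–H and O4′–H may add to acid‑protonated prenyl alkenes and close chromans, and released formaldehyde may attack the resorcinol ring.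
   - Fallback: it sets out from 18 and returns at 20. Brønsted‑acid solvolysis of the MOM ethers is replaced by silyl transfer under buffered conditions.
   - PPTS in acetone–H2O (rt) hydrolyses only the activated acetal, and 19 is isolated.
   - TMSOTf with 2,2′‑bipyridyl (MeCN, 0 °C→rt) exchanges each aryl MOM group for silicon to give the tris(trimethylsilyl) ether F5.
   - Addition of water (or catalytic K2CO3 in MeOH, 0 °C) desilylates F5 to 20 without any strong acid.

3. **Step 3.**
   - Risk: nothing distinguishes the first MOM cleavage from the second, so over‑deprotection competes, and the new ortho‑prenylphenol stays exposed to acid.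
   - Fallback: it sets out from resorcinol 1 and returns at phenol 6. The two oxygens are differentiated before the prenyl group is present.
   - An excess of 1 with one equivalent of MOMCl (K2CO3, acetone) gives 3‑(methoxymethoxy)phenol F6, and surplus 1 is washed out with water.
   - Dihydropyran with PPTS (CH2Cl2, rt) gives the mixed MOM/THP bis‑acetal F7.
   - n‑BuLi (THF, 0 °C) metalates between the two acetal oxygens to the aryllithium F8, and prenyl bromide 3 gives the prenylated mixed acetal F9.
   - PPTS in EtOH (50 °C) removes only the more labile THP group to give 6.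

**Further compounds**
F1 | step 9 | [2,4‑bis(methoxymethoxy)‑5‑prenylphenyl]lithium | [Li]c1cc(CC=C(C)C)c(OCOC)cc1OCOC
F2 | step 9 | 1‑[2,4‑bis(methoxymethoxy)‑5‑prenylphenyl]ethan‑1‑one | CC(=O)c1cc(CC=C(C)C)c(OCOC)cc1OCOC
F3 | step 9 | (E)‑1‑[2,4‑bis(methoxymethoxy)‑5‑prenylphenyl]ethan‑1‑one O‑[3‑(methoxymethoxy)‑2‑prenylphenyl]oxime | C/C(=N\Oc1cccc(OCOC)c1CC=C(C)C)c1cc(CC=C(C)C)c(OCOC)cc1OCOC
F4 | step 9 | 2‑[2,4‑bis(methoxymethoxy)‑5‑prenylphenyl]‑6‑(methoxymethoxy)‑7‑prenylbenzofuran | COCOc1cc(OCOC)c(CC=C(C)C)cc1-c1cc2ccc(OCOC)c(CC=C(C)C)c2o1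
F5 | step 10 | eryvarin Q tris(trimethylsilyl) ether | C[Si](C)(C)Oc1cc(O[Si](C)(C)C)c(CC=C(C)C)cc1-c1oc2c(CC=C(C)C)c(O[Si](C)(C)C)ccc2c1C=O
F6 | step 3 | 3‑(methoxymethoxy)phenol | COCOc1cccc(O)c1
F7 | step 3 | 2‑[3‑(methoxymethoxy)phenoxy]tetrahydro‑2H‑pyran (racemic) | COCOc1cccc(OC2CCCCO2)c1
F8 | step 3 | [2‑(methoxymethoxy)‑6‑(tetrahydro‑2H‑pyran‑2‑yloxy)phenyl]lithium (racemic) | [Li]c1c(OCOC)cccc1OC1CCCCO1
F9 | step 3 | 2‑[3‑(methoxymethoxy)‑2‑prenylphenoxy]tetrahydro‑2H‑pyran (racemic) | COCOc1cccc(OC2CCCCO2)c1CC=C(C)C
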